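The ring atoms are called O1, C2 (bears aryl), C3 (bears CH2OH), C4 (bears the carbinol carbon Cα) and C5 (methylene). The plan rests on raising C5 to a lactone carbonyl. The feature exploited is the cis C2/C3 pair of that γ-butyrolactone ring, which divides into an aldehyde (O1, C2) and an enal homoenolate (C3–C4–C5). One carbene-catalysed annulation makes C2–C3 and O1–C5, closes the ring and sets both stereocentres. Its precursors are O-tosylvanillin and (E)-3-(2-furyl)acrolein, with the furan masking the hydroxymethyl carbon. Afterwards C4 is aroylated trans, Cα is set by chelation-controlled reduction, C5 is deoxygenated and the protecting groups are removed.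

Key step: step 2

Target configuration, read from the SMILES: C2 S, C3 S, C4 R, Cα S. This means 2,3-cis and 3,4-trans. The locants C2–C5 and Cα in the Why lines follow the numbering above, whereas the systematic names use their own locants.

Assumption: the sense of induction in step 2 is assigned by analogy with related homoenolate annulations. Both antipodes of the triazolium salt are commercial, and the one that leads to (4R,5S)-4 is meant.

Step 1
Reactants: 1 vanillin
Product: 2 O-tosylvanillin (4-formyl-2-methoxyphenyl 4-methylbenzenesulfonate)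
Conditions: TsCl (1.1 equiv), Et3N (1.5 equiv), 4-(dimethylamino)pyridine (cat.), CH2Cl2, 0 °C → rt
Reagents that add atoms: p-toluenesulfonyl chloride, Cc1ccc(S(=O)(=O)Cl)cc1
Why: Base-mediated O-sulfonylation of a phenol is routine, and the sulfonate both raises the electrophilicity of the formyl group and switches off the para-oxygen donor for every later acidic step.

Step 2
Reactants: 2 O-tosylvanillin; 3 (E)-3-(furan-2-yl)acrolein
Product: 4 (4R,5S)-4-(furan-2-yl)-5-[3-methoxy-4-(tosyloxy)phenyl]dihydrofuran-2(3H)-one (4,5-cis)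
Conditions: (5aS,10bR)-2-mesityl-5a,10b-dihydro-4H,6H-indeno[2,1-b][1,2,4]triazolo[4,3-d][1,4]oxazinium tetrafluoroborate (10 mol %), 1,8-diazabicyclo[5.4.0]undec-7-ene (15 mol %), Ti(OiPr)4 (20 mol %), 4 Å sieves, CH2Cl2, 0 °C → rt; 2 (1.5 equiv), 3 added slowly
Reagents that add atoms: none
Why: Addition of the free carbene to the formyl carbon of 3 followed by a formal 1,2-proton shift produces a conjugated enaminol (homoenolate equivalent) that is nucleophilic at the former β-carbon, and this carbon (C3) bonds to the titanium-activated formyl carbon of 2 (C2). Tautomerisation of the resulting enol gives an acyl azolium at C5, which the new C2 alkoxide attacks in a 5-exo-trig addition–elimination that closes the lactone ring through O1–C5 and expels the carbene for the next turnover. The closest known reaction type is the carbene-catalysed conjugate-umpolung formal (3+2) annulation of β-aryl and β-heteroaryl enals with aromatic aldehydes to cis-γ-butyrolactones, combined with the known Ti(OiPr)4 co-catalysis of homoenolate additions. C3 is controlled by the fused indane of the catalyst, which blocks one face of the homoenolate, and C2 by the tetravalent titanium centre, which binds the enaminol oxygen and the aldehyde oxygen together so that one aldehyde face is presented and aryl and furyl end up cis. The step needs cross-coupling in preference to enal self-annulation and benzoin formation: the sulfonate makes the formyl group of 2 more electrophilic than the donor-conjugated formyl group of 3, 2 is kept in excess while 3 is added slowly, and benzoin-type adducts of 2 form reversibly. The furyl group stabilises the homoenolate as an aryl group does and offers no leaving group beside the nucleophilic carbon, so β-elimination cannot compete.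

Step 3
Reactants: 4 cis furyl lactone
Product: 6 (2S,3R)-2-[3-methoxy-4-(tosyloxy)phenyl]-5-oxooxolane-3-carboxylic acid (2,3-cis), via acyl formate 5 (not isolated)
Conditions: O3, CH2Cl2–MeOH, −78 °C (Sudan Red 7B end point); Me2S, −78 °C → rt
Reagents that add atoms: ozone, [O-][O+]=O
Why: Ozonolysis cleaves both electron-rich furan C=C bonds far faster than it touches the sulfonate-deactivated arene, leaving C3 attached to an acyl formate that methanol solvolyses at the formyl carbon to the free acid (furan as carboxyl surrogate), and no bond to C2 or C3 is broken, so the cis pair is kept.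

Step 4
Reactants: 6 cis lactone acid
Product: 8 (4S,5S)-4-[(tert-butyldimethylsilyloxy)methyl]-5-[3-methoxy-4-(tosyloxy)phenyl]dihydrofuran-2(3H)-one, via hydroxymethyl lactone 7 (not isolated)
Conditions: BH3·THF (1.5 equiv), THF, 0 °C → rt; MeOH quench, evaporation; then TBSCl (1.3 equiv), imidazole (2.5 equiv), CH2Cl2, 0 °C
Reagents that add atoms: tert-butyldimethylsilyl chloride, CC(C)(C)[Si](C)(C)Cl
Why: Chemoselective borane reduction takes a free carboxylic acid through its acyloxyborane much faster than a lactone or an aryl sulfonate, and immediate silylation of the crude primary alcohol blocks migration of the acyl group from O1 to the new hydroxyl (translactonisation).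

Step 5
Reactants: 9 vanillic acid
Product: 10 3-methoxy-4-(tosyloxy)benzoic acid
Conditions: TsCl (1.1 equiv), NaOH (2.3 equiv), H2O–THF, 0 °C → rt; then aq. HCl
Reagents that add atoms: p-toluenesulfonyl chloride, Cc1ccc(S(=O)(=O)Cl)cc1
Why: Under Schotten–Baumann-type conditions the phenoxide is sulfonylated while any mixed carboxylic–sulfonic anhydride hydrolyses back, so acidification should deliver the protected acid.

Step 6
Reactants: 10 3-methoxy-4-(tosyloxy)benzoic acid
Product: 11 3-methoxy-4-(tosyloxy)benzoyl chloride
Conditions: (COCl)2 (1.5 equiv), DMF (cat.), CH2Cl2, 0 °C → rt; evaporation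
Reagents that add atoms: oxalyl chloride, O=C(Cl)C(=O)Cl
Why: Vilsmeier-type activation with oxalyl chloride and catalytic DMF converts the acid into its chloride with gaseous by-products only, and the aryl sulfonate is inert.

Step 7
Reactants: 8 silyl-protected cis lactone; 11 3-methoxy-4-(tosyloxy)benzoyl chloride
Product: 13 (3S,4S,5S)-3-[3-methoxy-4-(tosyloxy)benzoyl]-4-[(tert-butyldimethylsilyloxy)methyl]-5-[3-methoxy-4-(tosyloxy)phenyl]dihydrofuran-2(3H)-one (3,4-trans and 4,5-cis), via lithium enolate 12 (not isolated)
Conditions: LiN(SiMe3)2 (2.1 equiv), THF, −78 °C; 11 (1.05 equiv), −78 → −40 °C; AcOH quench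
Reagents that add atoms: none
Why: This is a crossed Claisen-type C-acylation of a lactone lithium enolate by an aroyl chloride, with the second equivalent of base taking up the acidic product; the acyl group enters C4 on the face opposite the cis C2 aryl and C3 silyloxymethyl groups, and the epimerisable β-dicarbonyl centre settles in the same 3,4-trans arrangement, so C4 is fixed both kinetically and thermodynamically.

Step 8
Reactants: 13 β-keto lactone
Product: 14 (3S,4S,5S)-3-{(S)-hydroxy[3-methoxy-4-(tosyloxy)phenyl]methyl}-4-[(tert-butyldimethylsilyloxy)methyl]-5-[3-methoxy-4-(tosyloxy)phenyl]dihydrofuran-2(3H)-one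
Conditions: Zn(BH4)2 (ethereal stock solution), Et2O–CH2Cl2, −40 → 0 °C; aq. NH4Cl
Reagents that add atoms: none
Why: In this chelation-controlled hydride reduction of an α-substituted β-keto ester, divalent zinc ties the aryl ketone oxygen to the lactone carbonyl oxygen and so holds one rotamer about C4–Cα, and hydride enters from the side of the C4–H bond and away from C3, which should give the syn (αS) carbinol while the lactone, silyl ether and sulfonates are untouched.

Step 9
Reactants: 14 β-hydroxy lactone
Product: 15 (3S,4S,5S)-3-{(S)-hydroxy[3-methoxy-4-(tosyloxy)phenyl]methyl}-4-[(tert-butyldimethylsilyloxy)methyl]-5-[3-methoxy-4-(tosyloxy)phenyl]oxolan-2-ol (lactol as an anomer mixture)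
Conditions: i-Bu2AlH (2.5 equiv), CH2Cl2, −78 °C; aq. potassium sodium tartrate
Reagents that add atoms: none
Why: Partial reduction of a γ-lactone with i-Bu2AlH stops at the aluminium hemiacetal at −78 °C, the first equivalent being consumed by the free hydroxyl, and the silyl ether and aryl sulfonates are inert under these conditions.

Step 10
Reactants: 15 lactol
Product: 16 (S)-{(3R,4S,5S)-4-[(tert-butyldimethylsilyloxy)methyl]-5-[3-methoxy-4-(tosyloxy)phenyl]oxolan-3-yl}[3-methoxy-4-(tosyloxy)phenyl]methanol
Conditions: Et3SiH (5 equiv), BF3·OEt2 (2 equiv), CH2Cl2, −78 → −40 °C; aq. NaHCO3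
Reagents that add atoms: none
Why: In this ionic hydrogenation of a lactol, BF3 ionises only the anomeric C5–OH to the cyclic oxocarbenium ion, which Et3SiH reduces, whereas C2–O1 and Cα–OH should stay intact because their benzylic cations are destabilised by the para sulfonates, and no stereocentre of the target is touched.

Step 11
Reactants: 16 protected oxolane
Product: 18 (S)-(4-hydroxy-3-methoxyphenyl)[(3R,4S,5S)-5-(4-hydroxy-3-methoxyphenyl)-4-(hydroxymethyl)oxolan-3-yl]methanol (target), via diol bis-tosylate 17 (not isolated)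
Conditions: camphor-10-sulfonic acid (10 mol %), MeOH, 0 °C → rt; then Mg turnings (excess), MeOH, rt; aq. NH4Cl
Reagents that add atoms: none
Why: Acid-catalysed methanolysis of the primary silyl ether is run while both arenes are still deactivated, and magnesium in methanol then cleaves the two aryl O–S bonds by electron transfer (reductive desulfonylation) under mild conditions that should not open C2–O1 or Cα–O through quinone methides.

Compound list
1 | vanillin (4-hydroxy-3-methoxybenzaldehyde) | COc1cc(C=O)ccc1O | starting material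
2 | O-tosylvanillin | COc1cc(C=O)ccc1OS(=O)(=O)c1ccc(C)cc1 | intermediate
3 | (E)-3-(furan-2-yl)acrolein | O=C/C=C/c1ccco1 | starting material
4 | (4R,5S)-4-(furan-2-yl)-5-[3-methoxy-4-(tosyloxy)phenyl]dihydrofuran-2(3H)-one, cis | O=C1C[C@@H](c2ccco2)[C@@H](c2ccc(OS(=O)(=O)c3ccc(C)cc3)c(OC)c2)O1 | intermediate
5 | formic (2S,3R)-2-[3-methoxy-4-(tosyloxy)phenyl]-5-oxooxolane-3-carboxylic anhydride (acyl formate) | O=C1C[C@@H](C(=O)OC=O)[C@@H](c2ccc(OS(=O)(=O)c3ccc(C)cc3)c(OC)c2)O1 | intermediate
6 | (2S,3R)-2-[3-methoxy-4-(tosyloxy)phenyl]-5-oxooxolane-3-carboxylic acid, cis | O=C1C[C@@H](C(=O)O)[C@@H](c2ccc(OS(=O)(=O)c3ccc(C)cc3)c(OC)c2)O1 | intermediate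
7 | (4S,5S)-4-(hydroxymethyl)-5-[3-methoxy-4-(tosyloxy)phenyl]dihydrofuran-2(3H)-one | O=C1C[C@@H](CO)[C@@H](c2ccc(OS(=O)(=O)c3ccc(C)cc3)c(OC)c2)O1 | intermediate
8 | (4S,5S)-4-[(tert-butyldimethylsilyloxy)methyl]-5-[3-methoxy-4-(tosyloxy)phenyl]dihydrofuran-2(3H)-one | O=C1C[C@@H](CO[Si](C)(C)C(C)(C)C)[C@@H](c2ccc(OS(=O)(=O)c3ccc(C)cc3)c(OC)c2)O1 | intermediate
9 | vanillic acid (4-hydroxy-3-methoxybenzoic acid) | COc1cc(C(=O)O)ccc1O | starting material
10 | 3-methoxy-4-(tosyloxy)benzoic acid | COc1cc(C(=O)O)ccc1OS(=O)(=O)c1ccc(C)cc1 | intermediate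
11 | 3-methoxy-4-(tosyloxy)benzoyl chloride | COc1cc(C(=O)Cl)ccc1OS(=O)(=O)c1ccc(C)cc1 | intermediate
12 | lithium enolate of 8 | [Li+].[O-]C1=C[C@@H](CO[Si](C)(C)C(C)(C)C)[C@@H](c2ccc(OS(=O)(=O)c3ccc(C)cc3)c(OC)c2)O1 | intermediate
13 | (3S,4S,5S)-3-aroyl lactone (aroyl = 3-methoxy-4-(tosyloxy)benzoyl), 3,4-trans, 4,5-cis | O=C1[C@H](C(=O)c2ccc(OS(=O)(=O)c3ccc(C)cc3)c(OC)c2)[C@@H](CO[Si](C)(C)C(C)(C)C)[C@@H](c2ccc(OS(=O)(=O)c3ccc(C)cc3)c(OC)c2)O1 | intermediate
14 | (3S,4S,5S)-3-[(S)-aryl(hydroxy)methyl] lactone | O=C1[C@H]([C@H](O)c2ccc(OS(=O)(=O)c3ccc(C)cc3)c(OC)c2)[C@@H](CO[Si](C)(C)C(C)(C)C)[C@@H](c2ccc(OS(=O)(=O)c3ccc(C)cc3)c(OC)c2)O1 | intermediate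
15 | corresponding lactol (oxolan-2-ol), anomer mixture | OC1[C@H]([C@H](O)c2ccc(OS(=O)(=O)c3ccc(C)cc3)c(OC)c2)[C@@H](CO[Si](C)(C)C(C)(C)C)[C@@H](c2ccc(OS(=O)(=O)c3ccc(C)cc3)c(OC)c2)O1 | intermediate
16 | (2S,3S,4R,αS)-oxolane, silyl ether, bis-tosylate | C1[C@H]([C@H](O)c2ccc(OS(=O)(=O)c3ccc(C)cc3)c(OC)c2)[C@@H](CO[Si](C)(C)C(C)(C)C)[C@@H](c2ccc(OS(=O)(=O)c3ccc(C)cc3)c(OC)c2)O1 | intermediate
17 | (2S,3S,4R,αS)-oxolane diol, bis-tosylate | C1[C@H]([C@H](O)c2ccc(OS(=O)(=O)c3ccc(C)cc3)c(OC)c2)[C@@H](CO)[C@@H](c2ccc(OS(=O)(=O)c3ccc(C)cc3)c(OC)c2)O1 | intermediate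
18 | (S)-(4-hydroxy-3-methoxyphenyl)[(3R,4S,5S)-5-(4-hydroxy-3-methoxyphenyl)-4-(hydroxymethyl)oxolan-3-yl]methanol | COc1cc([C@@H](O)[C@H]2CO[C@H](c3ccc(O)c(OC)c3)[C@@H]2CO)ccc1O | target

Total step count: 11. Longest linear sequence: 9 steps (steps 1–4 and 7–11, from vanillin). Steps 5 and 6 form a two-step side branch.

Steps most likely to fail

Step 2. The enantioselectivity or cis selectivity may be insufficient, or the enal may couple with itself instead of with 2. The fallback keeps the same bond formation but takes absolute configuration from a resolution instead of from the catalyst. It sets out from 2 and 3. The achiral carbene from 1,3-dimesitylimidazolium chloride and 1,8-diazabicyclo[5.4.0]undec-7-ene in THF should give the racemic cis lactone F1, with the trans isomer removed by chromatography. Ozonolysis as in step 3 then leads through the racemic acyl formate F2 to the racemic cis acid F3. Crystallisation with 1-phenylethylamine (whichever single enantiomer pairs better with 6) should deposit the diastereomerically pure ammonium salt F4. Acidification of F4 comes back to the route at 6.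

Step 8. Facial selectivity may be poor if the zinc chelate is incomplete, or the reduction may stall through enolisation of the β-keto lactone. The fallback moves control of Cα from the substrate to a chiral reagent. It sets out from 13 and uses Noyori–Ikariya asymmetric transfer hydrogenation with RuCl[(S,S)-TsDPEN](p-cymene) in HCO2H–Et3N (TsDPEN = N-tosyl-1,2-diphenylethylenediamine). This ligand antipode delivers hydride to aryl ketones to give the (S)-carbinol. The labile C4 centre keeps equilibrating to the trans arrangement under these dynamic kinetic resolution conditions. The fallback comes back at 14 and makes no compound outside the list (entry F0).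

Step 10. The side chain may be lost from the oxocarbenium ion by a retro-aldol-type fragmentation. The silyl group may also be lost, followed by internal acetal formation, or C4 may epimerise through the enol ether. The fallback closes the ring without any cation. It sets out from 15, which NaBH4 in THF–MeOH at 0 °C should reduce to the ring-opened triol F5, with C2, C3, C4 and Cα unchanged. TsCl in pyridine at 0 °C should sulfonylate only the single primary hydroxyl, at C5, to give the primary tosylate F6. NaH in THF at 0 °C then triggers a 5-exo-tet Williamson closure in which the C2 alkoxide displaces the C5 sulfonate, and this comes back at 16. The C2–O bond is never broken, so the cis relation is retained, and the Cα alkoxide could only form an oxetane.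

Further compounds
F1 | step 2 | racemic cis-4-(furan-2-yl)-5-[3-methoxy-4-(tosyloxy)phenyl]dihydrofuran-2(3H)-one | O=C1C[C@@H](c2ccco2)[C@@H](c2ccc(OS(=O)(=O)c3ccc(C)cc3)c(OC)c2)O1.O=C1C[C@H](c2ccco2)[C@H](c2ccc(OS(=O)(=O)c3ccc(C)cc3)c(OC)c2)O1
F2 | step 2 | racemic cis acyl formate | O=C1C[C@@H](C(=O)OC=O)[C@@H](c2ccc(OS(=O)(=O)c3ccc(C)cc3)c(OC)c2)O1.O=C1C[C@H](C(=O)OC=O)[C@H](c2ccc(OS(=O)(=O)c3ccc(C)cc3)c(OC)c2)O1
F3 | step 2 | racemic cis-2-[3-methoxy-4-(tosyloxy)phenyl]-5-oxooxolane-3-carboxylic acid | O=C1C[C@@H](C(=O)O)[C@@H](c2ccc(OS(=O)(=O)c3ccc(C)cc3)c(OC)c2)O1.O=C1C[C@H](C(=O)O)[C@H](c2ccc(OS(=O)(=O)c3ccc(C)cc3)c(OC)c2)O1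
F4 | step 2 | 1-phenylethylammonium salt of 6 (one diastereomer; the SMILES omits the configuration of the amine) | O=C1C[C@@H](C(=O)[O-])[C@@H](c2ccc(OS(=O)(=O)c3ccc(C)cc3)c(OC)c2)O1.CC([NH3+])c1ccccc1
F0 | step 8 | none | none
F5 | step 10 | ring-opened triol (C2–OH, C5–OH and Cα–OH free, silyl ether kept) | OC[C@H]([C@H](O)c1ccc(OS(=O)(=O)c2ccc(C)cc2)c(OC)c1)[C@@H](CO[Si](C)(C)C(C)(C)C)[C@@H](c1ccc(OS(=O)(=O)c2ccc(C)cc2)c(OC)c1)O
F6 | step 10 | C5 primary tosylate of the triol | Cc1ccc(S(=O)(=O)OC[C@H]([C@H](O)c2ccc(OS(=O)(=O)c3ccc(C)cc3)c(OC)c2)[C@@H](CO[Si](C)(C)C(C)(C)C)[C@@H](c2ccc(OS(=O)(=O)c3ccc(C)cc3)c(OC)c2)O)cc1
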